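**Missing material.** Ochre can't have kept all the target it made: at 12.0 min its target and electrophile add up to 78.0% of the charge.

common to all: electrophile 0.80 M
- ochre: free base 2 equiv; protonated nucleophile 1.5 equiv; temperature 100 °C; the very flask that is asked about, followed so far
- grey: free base 2 equiv; protonated nucleophile 1.5 equiv; temperature 95 °C; run made earlier
- flask: free base 2.00 equiv; protonated nucleophile 1.50 equiv; temperature 100 °C; time 12 min

| run | time / min | target / % | electrophile / % |
|---|---|---|---|
| ochre | 2.00 | 29 | 71 |
| ochre | 4.00 | 40 | 54 |
| ochre | 6.00 | 49 | 44 |
| ochre | 8.00 | 48 | 36 |
| ochre | 10.0 | 48 | 28 |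
| ochre | 12.0 | 55 | 23 |
| grey | 2.00 | 15 | 82 |
| grey | 4.00 | 33 | 70 |
| grey | 6.00 | 35 | 54 |
| grey | 8.00 | 44 | 46 |
| grey | 10.0 | 43 | 43 |
| grey | 12.0 | 49 | 32 |

(readings scatter by 2 percentage points)

- removed target is counted in

- dawn: at 12 min take out 90% of the target then present, then wait 6.0 min
- midnight: at 12 min raise the temperature by 15 K, then wait 6.0 min
- summer: change nothing and wait 6.0 min more

* target, in percent of the electrophile first charged, at 12 min
* what to do for the largest gain in target; "none" if nothing gains more than 2 percentage points (dawn / midnight / summer / none)
* target present, with what was taken out counted in, in percent of the electrophile first charged, after dawn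
* target present, with what was taken out counted in, in percent of the electrophile first charged, after summer

**The fork.** I assumed that whatever attacks electrophile also attacks target, and I followed one attack. It makes target or loses target, at odds of electrophile against s × target. From 6.00 min to 12.0 min ochre lost 21 percentage points of electrophile, the missing material grew by 15 points, and target over electrophile averaged 1.75. So I read s = 0.408, the selectivity factor: the chance of attack on target against that on electrophile, at equal amounts. Summing the fork gives target = (x^s − x)/(1 − s), where x is the fraction of electrophile left, and the clock doesn't enter. The curve peaks where x = s × target, at x = 22.0% and target 53.9%.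

**Waiting.** Ochre's reading of 23% electrophile puts target now at 53.9%, which is my figure. Successive spans of 6.00 min cost 56 points and then 21 points of electrophile. The same shrinkage leaves x = 15.1% after 6.0 min, below the peak, so summer ends at 52.6%.

**Taking out.** Dawn leaves 5.39% in the pot. The fork run from there to the same x gains 6.3 points, more than the margin, for a total of 60.2%.

**Heating.** Grey reads s as 0.334, but on readings scattered by 2 points I can't tell how heat moves s. With s held, heat carries the flask further past the peak, so I booked no gain for midnight and chose dawn.

**The result.** The forecast gave 53% now, 59.5% after dawn and 47% after summer, where my own figure for summer was 52.6%: “Dawn is best.” The flask gives 54.0% now, 60.6% after dawn and 54.1% after summer. The gains are 6.6 points for dawn, 2.2 points for midnight and 0.065 points for summer, so the choice is dawn.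

    electrophile + nucleophile → acid set free + target (k = 0.0300 M⁻¹ s⁻¹, Ea = 85.0 kJ mol⁻¹)
    nucleophile + acid set free ⇌ protonated nucleophile, settled at all times (K = 2700 M⁻¹, ΔH = −34.0 kJ mol⁻¹)
    acid set free + free base ⇌ salt of the base (K = 39000 M⁻¹, k = 0.750 M⁻¹ s⁻¹, Ea = 64.0 kJ mol⁻¹, ΔH = −30.0 kJ mol⁻¹)
    nucleophile + target → over-reaction product (k = 0.0120 M⁻¹ s⁻¹, Ea = 56.0 kJ mol⁻¹)
    (constants at 100 °C)

**Same fork.** At 12.0 min the flask holds 25.4% electrophile and 54.0% target, so the fork there makes target 1.15 times as fast as it uses it. The neighbour charged at a quarter of the strength keeps the equivalents and the time, and has 45.6% electrophile left at 12.0 min. The curve puts its target at 45.6%, and that neighbour holds 45.8%.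

(The readings come from a simulation with made-up constants, noise included.)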